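In a one-step world, where solid substrate turned over with a fixed chance per minute, the percent curve would not depend on the charge. A solid need not obey that. If going into solution is the rate-limiting step, the solid acts like a pump delivering a fixed amount per minute, zero-order in the charge.

| flask | solid substrate | acid | scavenger | protic impurity | remark | time |
|---|---|---|---|---|---|---|
| ochre | 0.10 M | 1 mM | 0.080 M | 0.10 M | the very flask that is asked about, followed so far |  |
| green | 0.050 M | 1 mM | 0.080 M | 0.10 M | run made earlier |  |
| flask | 0.10 M | 1.00 mM | 0.0800 M | 0.100 M |  | 15 min |

| run | time / min | solid substrate / % | target / % |
|---|---|---|---|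
| ochre | 0.200 | 99.3 | 0.7 |
| ochre | 0.500 | 99.5 | 1.3 |
| ochre | 1.33 | 98.6 | 0 |
| ochre | 2.50 | 97.5 | 0 |
| green | 4.00 | 95.3 | 1.4 |
| green | 8.00 | 90.0 | 3.9 |
| green | 12.0 | 85.8 | 6.0 |
| green | 15.0 | 83.3 | 8.0 |

(standard deviation of a reading: 0.5 percentage points)

- acid is the free proton; pH is minus the decimal logarithm of its molar concentration
- given per volume of solution although it is solid: solid substrate
- at the start none of the solid substrate is in solution
- what has only dissolved of solid substrate counts as not reacted

* part of the solid substrate that has reacted (what has only dissolved counts as not reacted) at 15 min
* pH of the solution at 15 min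

The green run lost 16.7% of its 0.050 M by 15.0 min, so I read a feed of 0.557 mM/min. I folded the givens into one number, feed times time over charge, which is the part of the charge delivered so far: 8.35% for the ochre flask at 15 min. I call it the delivered share, and it was my estimate of c, half of green's loss.

Was one number enough? Not surely. At 2.50 min the last ochre reading showed a loss of 2.50%, more than the 1.39% the same reckoning gives, a gap of 1.1 percentage points against a scatter of 0.5 points. I kept the number with that doubt, since green's readings run to 15.0 min and ochre's stop at 2.50 min.

The forecast said 16% and pH 3, finding “no sign of solubility-limited zero-order behaviour”; its c is twice my figure. On pH I had no reading and no figure of my own.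

The ochre flask gave 8.17% reacted at pH 3.00, beside the delivered share of 8.35%. Its starting material stood at 0.268% of the charge at 1.50 min and at 0.286% at 15.0 min.

    starting material + protic impurity → quenched substrate (k = 11.0 /M/min)
    starting material + acid → weak acid + acid + target (k = 910 /M/min)
    solid substrate ⇌ starting material, rate k3*(cs3 - [starting material]) while solid is left; crystals form when [starting material] > cs3 (solubility = 8.00 mM, k = 0.0730 /min)
    weak acid + scavenger → scavenged by-product (k = 150 /M/min)
    starting material + weak acid ⇌ idle adduct, settled at all times (K = 8.80 /M)
    starting material → weak acid + target (k = 0.00280 /min)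
    weak acid ⇌ conjugate base + acid, settled at all times (K = 7.90 × 10⁻¹⁰ M)

The neighbour flask with 0.025 M of solid substrate, its other charges and time as in the recipe, has a delivered share of 33.4%, and it reacted 32.7%.

(The runs come from a simulation from invented constants; scatter was added.)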